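**Retrosynthetic overview**
1. Feature: ring A of the 2,3-dihydrobenzofuran (C3a, C4, C5, C6, C7, C7a) has one carbon substituent, at C5, para to the O1-bearing C7a and meta to C3a. C4–C5(–C)–C6–C7 maps onto C6–C5(–CO2Me)–C4–C3 of methyl coumalate. C3a/C7a map onto Cα/C=O of a γ-butyrolactone that already holds O1, C2, C3 (ring B) and the side chain C1'/C2'.
2. Endgame: the acrylic acid C=C at C5 (Knoevenagel–Doebner, malonic acid) and the C2'O–acyl bond (Mitsunobu, p-coumaric acid) are cut back to a C5 methyl ester carrying a C2' silyl ether.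
3. Key disconnection: C3a–C4 and C7a–C7. Ring A comes from methyl coumalate and the lactone silyl ketene acetal by inverse-demand Diels–Alder reaction, then loss of CO2 and silanol.
4. Lactone: C1' comes from methyl (S)-3-hydroxy-2-methylpropanoate and C2 from a reagent-controlled allylboration, followed by hydroboration and oxidative lactonization.
5. Ring order: ring B first (as the lactone), ring A second; ring C (4-hydroxyphenyl) is bought with p-coumaric acid.

Key step: step 7

Remark: benzofuran numbering is used for the core (O1, C2, C3, C3a, C4–C7, C7a); C1' is the side-chain CH(CH3) and C2' its CH2O. The target is (2S,1'S). Borane 5 and LiN(iPr)2 are taken as commercial solutions, and p-coumaric acid as the commercial (E)-isomer.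

**Step 1**
Reactants: 1 methyl (S)-3-hydroxy-2-methylpropanoate
Product: 2 methyl (S)-2-methyl-3-(triisopropylsilyloxy)propanoate
Conditions: TIPSCl, imidazole, DMF, 0 °C → rt
Reagents that add atoms: triisopropylsilyl chloride, CC(C)[Si](Cl)(C(C)C)C(C)C
Why: Imidazole-assisted silylation of a primary alcohol leaves the α-stereocentre (future C1') untouched, and the bulky ether is chosen to survive LiN(iPr)2, 110 °C and iBu2AlH later on.

**Step 2**
Reactants: 2 methyl (S)-2-methyl-3-(triisopropylsilyloxy)propanoate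
Product: 4 (S)-2-methyl-3-(triisopropylsilyloxy)propanal, via aluminium hemiacetal 3 (not isolated)
Conditions: iBu2AlH, CH2Cl2, −78 °C; aq. KNaC4H4O6 (tartrate)
Reagents that add atoms: none
Why: This is a partial ester reduction in which tetrahedral adduct 3 persists at −78 °C and releases the aldehyde only on quenching; the epimerizable aldehyde is used at once without chromatography.

**Step 3**
Reactants: 4 (S)-2-methyl-3-(triisopropylsilyloxy)propanal; 5 (−)-B-allyldiisopinocampheylborane (the enantiomer built from (+)-α-pinene)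
Product: 7 (2S,3S)-2-methyl-1-(triisopropylsilyloxy)hex-5-en-3-ol, via borinate ester 6 (not isolated)
Conditions: Et2O/pentane, −78 °C; then NaOH, H2O2, 0 °C → rt
Reagents that add atoms: none
Why: In this Brown asymmetric allylboration through a closed chair transition state, the isopinocampheyl groups send the allyl group to the Si face of the aldehyde, which sets the carbinol carbon (future C2) as S, syn to the methyl group, under reagent control.

**Step 4**
Reactants: 7 (2S,3S)-2-methyl-1-(triisopropylsilyloxy)hex-5-en-3-ol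
Product: 9 (4S,5S)-5-methyl-6-(triisopropylsilyloxy)hexane-1,4-diol, via B-alkyl-9-BBN adduct 8 (not isolated)
Conditions: 9-BBN (excess), THF, 0 °C → rt; then NaOH, H2O2, 0 °C
Reagents that add atoms: hydrogen peroxide, OO
Why: Anti-Markovnikov hydroboration of the terminal alkene with a bulky borane and oxidation of the C–B bond affect no stereocentre, and the excess reagent allows for the free hydroxyl group.

**Step 5**
Reactants: 9 (4S,5S)-5-methyl-6-(triisopropylsilyloxy)hexane-1,4-diol
Product: 11 (5S)-5-[(2S)-1-(triisopropylsilyloxy)propan-2-yl]oxolan-2-one, via lactol 10 (not isolated)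
Conditions: TEMPO (cat.), PhI(OAc)2, CH2Cl2, rt
Reagents that add atoms: none
Why: In this TEMPO/PhI(OAc)2 oxidative lactonization of a 1,4-diol the oxoammonium species takes the primary alcohol first, the hydroxy aldehyde closes to lactol 10, and a second oxidation gives the γ-lactone (ring B) without breaking the C–O bond at the stereocentre.

**Step 6**
Reactants: 11 (5S)-5-[(2S)-1-(triisopropylsilyloxy)propan-2-yl]oxolan-2-one
Product: 13 tert-butyldimethyl({(5S)-5-[(2S)-1-(triisopropylsilyloxy)propan-2-yl]-4,5-dihydrofuran-2-yl}oxy)silane, via lithium enolate 12 (not isolated)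
Conditions: LiN(iPr)2, THF, −78 °C; TBSCl, DMPU, −78 °C → rt; pentane, filtration, no aqueous work-up
Reagents that add atoms: tert-butyldimethylsilyl chloride, CC(C)(C)[Si](C)(C)Cl
Why: Kinetic deprotonation and O-silylation of the lactone enolate in the presence of a polar cosolvent is the established access to isolable silyl ketene acetals of γ-butyrolactones, and the stereocentre γ to the carbonyl cannot epimerize.

**Step 7**
Reactants: 13 tert-butyldimethyl({(5S)-5-[(2S)-1-(triisopropylsilyloxy)propan-2-yl]-4,5-dihydrofuran-2-yl}oxy)silane; 14 methyl coumalate (methyl 2-oxo-2H-pyran-5-carboxylate, acid-free, 1.5 equiv)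
Product: 17 methyl (2S)-2-[(2S)-1-(triisopropylsilyloxy)propan-2-yl]-2,3-dihydro-1-benzofuran-5-carboxylate, via bridged lactone adduct 15 (not isolated), via cyclohexadiene 16 (not isolated)
Conditions: PhMe, 110 °C, Ar; then DBU (cat.), rt
Reagents that add atoms: none
Why: Proposed new method: the electron-rich C=C of 13 (lactone Cα = future C3a, acetal carbon = future C7a) should add across C6 and C3 of the electron-poor pyrone 14 in an inverse-electron-demand [4+2] cycloaddition to bridged lactone 15, which expels CO2 in a retro-[4+2] step to cyclohexadiene 16, and 16 aromatizes by loss of tBuMe2SiOH across C3a–C7a. The closest known reaction type is the decarboxylative Diels–Alder aromatization of methyl coumalate with enol ethers, 1,1-dialkoxyethenes and orthoester-derived ketene acetals to para-alkoxybenzoates; an endocyclic silyl ketene acetal of a γ-lactone has not been shown as the two-carbon partner. Ring A is closed by intermolecular [4+2] annulation of pyrone carbons C6, C5, C4 and C3 onto the C3a=C7a edge of the existing oxolane, which makes C3a–C4 and C7a–C7 while ring B stays closed. Regioselectivity rests on matched polarization: pyrone C6, β to the ester and the terminus of the vinylogous lactone acceptor, takes the nucleophilic Cα, so the acetal carbon bonds to C3 and the ester ends up at C5, para to O1. No new stereocentre survives, because every sp3 centre made in 15 and 16 becomes aromatic and endo/exo and facial selectivity are therefore irrelevant, while C2 and C1' carry no acidic hydrogen and the C2–O1 bond is never broken. The chemoselectivity needed is loss of the exocyclic silyloxy group and not of O1: silanolate is the better nucleofuge, the alkyl-substituted O1 is the better donor to the developing cation at C7a, and once DBU removes the vinylogously acidic C3a–H the exocyclic C7a–O bond is aligned with the π system, whereas cleavage of C7a–O1 would be the reverse of a 5-endo-trig addition.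

**Step 8**
Reactants: 17 methyl (2S)-2-[(2S)-1-(triisopropylsilyloxy)propan-2-yl]-2,3-dihydro-1-benzofuran-5-carboxylate
Product: 18 {(2S)-2-[(2S)-1-(triisopropylsilyloxy)propan-2-yl]-2,3-dihydro-1-benzofuran-5-yl}methanol
Conditions: iBu2AlH (2.5 equiv), CH2Cl2, −78 → 0 °C; aq. KNaC4H4O6 (tartrate)
Reagents that add atoms: none
Why: Full hydride reduction of an aryl ester to the benzylic alcohol leaves the silyl ether and the aryl alkyl ether inert, and it avoids the unreliable partial reduction of an electron-rich benzoate.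

**Step 9**
Reactants: 18 {(2S)-2-[(2S)-1-(triisopropylsilyloxy)propan-2-yl]-2,3-dihydro-1-benzofuran-5-yl}methanol
Product: 19 (2S)-2-[(2S)-1-(triisopropylsilyloxy)propan-2-yl]-2,3-dihydro-1-benzofuran-5-carbaldehyde
Conditions: MnO2 (activated, excess), CH2Cl2, rt
Reagents that add atoms: none
Why: Heterogeneous MnO2 oxidation is selective for benzylic alcohols and stops at the aldehyde.

**Step 10**
Reactants: 19 (2S)-2-[(2S)-1-(triisopropylsilyloxy)propan-2-yl]-2,3-dihydro-1-benzofuran-5-carbaldehyde
Product: 20 (2S)-2-[(2S)-1-hydroxypropan-2-yl]-2,3-dihydro-1-benzofuran-5-carbaldehyde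
Conditions: Bu4NF, THF, 0 °C → rt
Reagents that add atoms: none
Why: Fluoride-driven cleavage of the Si–O bond frees the primary alcohol, and the non-enolizable aryl aldehyde and both stereocentres tolerate the mildly basic medium.

**Step 11**
Reactants: 20 (2S)-2-[(2S)-1-hydroxypropan-2-yl]-2,3-dihydro-1-benzofuran-5-carbaldehyde; 21 (E)-p-coumaric acid
Product: 22 (2S)-2-[(2S)-5-formyl-2,3-dihydro-1-benzofuran-2-yl]propyl (E)-3-(4-hydroxyphenyl)prop-2-enoate
Conditions: PPh3, DIAD, THF, 0 °C → rt
Reagents that add atoms: none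
Why: In this Mitsunobu esterification the far more acidic carboxyl group, not the phenol, is deprotonated and displaces the alkoxyphosphonium group at the primary C2', so the phenol needs no protection and no stereocentre or alkene geometry is involved.

**Step 12**
Reactants: 22 (2S)-2-[(2S)-5-formyl-2,3-dihydro-1-benzofuran-2-yl]propyl (E)-3-(4-hydroxyphenyl)prop-2-enoate; 23 malonic acid
Product: 25 (E)-3-[(2S)-2-{(2S)-1-[(E)-3-(4-hydroxyphenyl)prop-2-enoyloxy]propan-2-yl}-2,3-dihydro-1-benzofuran-5-yl]prop-2-enoic acid (CNP0224846.1), via arylidenemalonic acid 24 (not isolated)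
Conditions: pyridine, piperidine (cat.), 85 °C; dilute HCl work-up
Reagents that add atoms: none
Why: Knoevenagel–Doebner condensation of a p-alkoxybenzaldehyde, followed by decarboxylation in pyridine, should give the (E)-cinnamic acid directly as the free acid, and the primary coumarate ester and the phenol are stable to the weak amine bases.

**Compound list**
1 | methyl (S)-3-hydroxy-2-methylpropanoate | C[C@@H](CO)C(=O)OC | starting material
2 | methyl (S)-2-methyl-3-(triisopropylsilyloxy)propanoate | C[C@@H](CO[Si](C(C)C)(C(C)C)C(C)C)C(=O)OC | intermediate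
3 | diisobutylaluminium hemiacetal of 4 (not isolated; acetal carbon undefined) | C[C@@H](CO[Si](C(C)C)(C(C)C)C(C)C)C(OC)O[Al](CC(C)C)CC(C)C | intermediate
4 | (S)-2-methyl-3-(triisopropylsilyloxy)propanal | C[C@@H](CO[Si](C(C)C)(C(C)C)C(C)C)C=O | intermediate
5 | (−)-B-allyldiisopinocampheylborane, allylbis[(1R,2S,3R,5R)-2,6,6-trimethylbicyclo[3.1.1]heptan-3-yl]borane | C=CCB([C@@H]1C[C@@H]2C[C@H]([C@H]1C)C2(C)C)[C@@H]1C[C@@H]2C[C@H]([C@H]1C)C2(C)C | starting material
6 | diisopinocampheylborinate of alcohol 7 (not isolated) | C[C@@H](CO[Si](C(C)C)(C(C)C)C(C)C)[C@@H](OB([C@@H]1C[C@@H]2C[C@H]([C@H]1C)C2(C)C)[C@@H]1C[C@@H]2C[C@H]([C@H]1C)C2(C)C)CC=C | intermediate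
7 | (2S,3S)-2-methyl-1-(triisopropylsilyloxy)hex-5-en-3-ol | C[C@@H](CO[Si](C(C)C)(C(C)C)C(C)C)[C@@H](O)CC=C | intermediate
8 | (2S,3S)-6-(9-borabicyclo[3.3.1]nonan-9-yl)-2-methyl-1-(triisopropylsilyloxy)hexan-3-ol (not isolated) | C[C@@H](CO[Si](C(C)C)(C(C)C)C(C)C)[C@@H](O)CCCB1C2CCCC1CCC2 | intermediate
9 | (4S,5S)-5-methyl-6-(triisopropylsilyloxy)hexane-1,4-diol | C[C@@H](CO[Si](C(C)C)(C(C)C)C(C)C)[C@@H](O)CCCO | intermediate
10 | (5S)-5-[(2S)-1-(triisopropylsilyloxy)propan-2-yl]oxolan-2-ol (lactol, not isolated; anomeric carbon undefined) | C[C@@H](CO[Si](C(C)C)(C(C)C)C(C)C)[C@@H]1CCC(O)O1 | intermediate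
11 | (5S)-5-[(2S)-1-(triisopropylsilyloxy)propan-2-yl]oxolan-2-one | C[C@@H](CO[Si](C(C)C)(C(C)C)C(C)C)[C@@H]1CCC(=O)O1 | intermediate
12 | lithium enolate of 11 (not isolated) | C[C@@H](CO[Si](C(C)C)(C(C)C)C(C)C)[C@@H]1CC=C([O-])O1.[Li+] | intermediate
13 | tert-butyldimethyl({(5S)-5-[(2S)-1-(triisopropylsilyloxy)propan-2-yl]-4,5-dihydrofuran-2-yl}oxy)silane | C[C@@H](CO[Si](C(C)C)(C(C)C)C(C)C)[C@@H]1CC=C(O[Si](C)(C)C(C)(C)C)O1 | intermediate
14 | methyl coumalate (methyl 2-oxo-2H-pyran-5-carboxylate) | COC(=O)C1=COC(=O)C=C1 | starting material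
15 | bridged adduct (not isolated): a 2-oxabicyclo[2.2.2]oct-5-en-3-one whose saturated two-carbon bridge is the C3a–C7a bond of the oxolane; OTBS on C7a, CO2Me on the alkene carbon next to the O-bearing bridgehead; new centres undefined | C[C@@H](CO[Si](C(C)C)(C(C)C)C(C)C)[C@@H]1CC2C3OC(=O)C(C=C3C(=O)OC)C2(O[Si](C)(C)C(C)(C)C)O1 | intermediate
16 | methyl (2S)-7a-(tert-butyldimethylsilyloxy)-2-[(2S)-1-(triisopropylsilyloxy)propan-2-yl]-2,3,3a,7a-tetrahydro-1-benzofuran-5-carboxylate (not isolated; C3a and C7a undefined) | C[C@@H](CO[Si](C(C)C)(C(C)C)C(C)C)[C@@H]1CC2C=C(C(=O)OC)C=CC2(O[Si](C)(C)C(C)(C)C)O1 | intermediate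
17 | methyl (2S)-2-[(2S)-1-(triisopropylsilyloxy)propan-2-yl]-2,3-dihydro-1-benzofuran-5-carboxylate | C[C@@H](CO[Si](C(C)C)(C(C)C)C(C)C)[C@@H]1Cc2cc(C(=O)OC)ccc2O1 | intermediate
18 | {(2S)-2-[(2S)-1-(triisopropylsilyloxy)propan-2-yl]-2,3-dihydro-1-benzofuran-5-yl}methanol | C[C@@H](CO[Si](C(C)C)(C(C)C)C(C)C)[C@@H]1Cc2cc(CO)ccc2O1 | intermediate
19 | (2S)-2-[(2S)-1-(triisopropylsilyloxy)propan-2-yl]-2,3-dihydro-1-benzofuran-5-carbaldehyde | C[C@@H](CO[Si](C(C)C)(C(C)C)C(C)C)[C@@H]1Cc2cc(C=O)ccc2O1 | intermediate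
20 | (2S)-2-[(2S)-1-hydroxypropan-2-yl]-2,3-dihydro-1-benzofuran-5-carbaldehyde | C[C@@H](CO)[C@@H]1Cc2cc(C=O)ccc2O1 | intermediate
21 | (E)-p-coumaric acid | OC(=O)/C=C/c1ccc(O)cc1 | starting material
22 | (2S)-2-[(2S)-5-formyl-2,3-dihydro-1-benzofuran-2-yl]propyl (E)-3-(4-hydroxyphenyl)prop-2-enoate | C[C@@H](COC(=O)/C=C/c1ccc(O)cc1)[C@@H]1Cc2cc(C=O)ccc2O1 | intermediate
23 | malonic acid | OC(=O)CC(=O)O | starting material
24 | arylidenemalonic acid from 22 (not isolated) | C[C@@H](COC(=O)/C=C/c1ccc(O)cc1)[C@@H]1Cc2cc(C=C(C(=O)O)C(=O)O)ccc2O1 | intermediate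
25 | (E)-3-[(2S)-2-{(2S)-1-[(E)-3-(4-hydroxyphenyl)prop-2-enoyloxy]propan-2-yl}-2,3-dihydro-1-benzofuran-5-yl]prop-2-enoic acid | C[C@@H](COC(=O)/C=C/c1ccc(O)cc1)[C@@H]1Cc2cc(/C=C/C(=O)O)ccc2O1 | target

**Total step count:** 12. **Longest linear sequence:** 12 steps (from 1).

**Steps most likely to fail**

**1. Step 7.** Three processes may interfere.
- The ketene acetal may be protonated by liberated silanol or by traces of acid.
- Stepwise conjugate addition at pyrone C6 with silyl transfer may replace the cycloaddition.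
- Ring B may open during aromatization.

The fallback sets out from 4, comes back at 17, and buys the arene instead of building it.
- Aldehyde 4 is homologated with dimethyl (1-diazo-2-oxopropyl)phosphonate (K2CO3, MeOH; Seyferth–Gilbert homologation in the Ohira–Bestmann form) to the alkyne (R)-triisopropyl[(2-methylbut-3-yn-1-yl)oxy]silane F1.
- Sonogashira coupling of F1 with commercial methyl 4-hydroxy-3-iodobenzoate (PdCl2(PPh3)2, CuI, Et3N, DMF, 60 °C) gives the alkynylphenol methyl 4-hydroxy-3-[(3R)-3-methyl-4-(triisopropylsilyloxy)but-1-yn-1-yl]benzoate F2.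
- F2 closes in the same flask by 5-endo-dig attack of the phenol to the benzofuran methyl 2-[(2S)-1-(triisopropylsilyloxy)propan-2-yl]-1-benzofuran-5-carboxylate F3.
- Catalyst-controlled asymmetric hydrogenation of the furan C2=C3 bond then sets C2 and gives 17. Conditions are Ru(cod)(2-methylallyl)2, a chiral N-heterocyclic carbene ligand, KOtBu and H2 in hexane, with the ligand enantiomer chosen for delivery of hydrogen to the face that gives 2S. The C2 epimer is a diastereomer and can be removed by chromatography.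

**2. Step 6.** C-silylation of the enolate may compete with O-silylation, and the ketene acetal may hydrolyse during isolation. The fallback sets out from 11, comes back at 17, and replaces the isolated silyl ketene acetal by an orthoester that releases an alkyl ketene acetal only in the hot reaction mixture.
- Lactone 11 is O-methylated with Me3OBF4 (CH2Cl2, rt) to the lactonium salt (5S)-2-methoxy-5-[(2S)-1-(triisopropylsilyloxy)propan-2-yl]-4,5-dihydro-3H-furan-1-ium tetrafluoroborate F4.
- NaOMe in MeOH converts F4 into the cyclic orthoester (5S)-2,2-dimethoxy-5-[(2S)-1-(triisopropylsilyloxy)propan-2-yl]oxolane F5.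
- Heated with 14 in mesitylene at about 160 °C, F5 loses methanol to the ketene acetal (2S)-5-methoxy-2-[(2S)-1-(triisopropylsilyloxy)propan-2-yl]-2,3-dihydrofuran F6.
- F6 is trapped by 14 as the methoxy-substituted bridged adduct F7.
- Loss of CO2 gives the methoxy-substituted cyclohexadiene F8, and loss of methanol gives 17.

**3. Step 11.** O-alkylation of the phenol and oligomer formation may compete with esterification, and the spent Mitsunobu reagents may be hard to remove from the polar product. The fallback sets out from 21 and 20, comes back at 22, and replaces the redox condensation by acylation with a phenol-protected acid.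
- Acid 21 is bis-silylated (TBSCl, imidazole, DMF) to tert-butyldimethylsilyl (E)-3-[4-(tert-butyldimethylsilyloxy)phenyl]prop-2-enoate F9.
- The silyl ester of F9 is hydrolysed selectively (K2CO3, aq. MeOH/THF, 0 °C) to (E)-3-[4-(tert-butyldimethylsilyloxy)phenyl]prop-2-enoic acid F10.
- Steglich esterification of F10 with 20 (EDC·HCl, DMAP, CH2Cl2) gives (2S)-2-[(2S)-5-formyl-2,3-dihydro-1-benzofuran-2-yl]propyl (E)-3-[4-(tert-butyldimethylsilyloxy)phenyl]prop-2-enoate F11.
- Buffered fluoride (Bu4NF, AcOH, THF, 0 °C) removes the aryl silyl ether of F11 to give 22.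

**Further compounds**
F1 | step 7 | (R)-triisopropyl[(2-methylbut-3-yn-1-yl)oxy]silane | C[C@@H](CO[Si](C(C)C)(C(C)C)C(C)C)C#C
F2 | step 7 | methyl 4-hydroxy-3-[(3R)-3-methyl-4-(triisopropylsilyloxy)but-1-yn-1-yl]benzoate | C[C@@H](CO[Si](C(C)C)(C(C)C)C(C)C)C#Cc1cc(C(=O)OC)ccc1O
F3 | step 7 | methyl 2-[(2S)-1-(triisopropylsilyloxy)propan-2-yl]-1-benzofuran-5-carboxylate | C[C@@H](CO[Si](C(C)C)(C(C)C)C(C)C)c1cc2cc(C(=O)OC)ccc2o1
F4 | step 6 | (5S)-2-methoxy-5-[(2S)-1-(triisopropylsilyloxy)propan-2-yl]-4,5-dihydro-3H-furan-1-ium tetrafluoroborate | C[C@@H](CO[Si](C(C)C)(C(C)C)C(C)C)[C@@H]1CCC(OC)=[O+]1.F[B-](F)(F)F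
F5 | step 6 | (5S)-2,2-dimethoxy-5-[(2S)-1-(triisopropylsilyloxy)propan-2-yl]oxolane | C[C@@H](CO[Si](C(C)C)(C(C)C)C(C)C)[C@@H]1CCC(OC)(OC)O1
F6 | step 6 | (2S)-5-methoxy-2-[(2S)-1-(triisopropylsilyloxy)propan-2-yl]-2,3-dihydrofuran | C[C@@H](CO[Si](C(C)C)(C(C)C)C(C)C)[C@@H]1CC=C(OC)O1
F7 | step 6 | methoxy-substituted bridged adduct (analogue of 15 with OMe on C7a) | C[C@@H](CO[Si](C(C)C)(C(C)C)C(C)C)[C@@H]1CC2C3OC(=O)C(C=C3C(=O)OC)C2(OC)O1
F8 | step 6 | methoxy-substituted cyclohexadiene (analogue of 16 with OMe on C7a) | C[C@@H](CO[Si](C(C)C)(C(C)C)C(C)C)[C@@H]1CC2C=C(C(=O)OC)C=CC2(OC)O1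
F9 | step 11 | tert-butyldimethylsilyl (E)-3-[4-(tert-butyldimethylsilyloxy)phenyl]prop-2-enoate | CC(C)(C)[Si](C)(C)OC(=O)/C=C/c1ccc(O[Si](C)(C)C(C)(C)C)cc1
F10 | step 11 | (E)-3-[4-(tert-butyldimethylsilyloxy)phenyl]prop-2-enoic acid | OC(=O)/C=C/c1ccc(O[Si](C)(C)C(C)(C)C)cc1
F11 | step 11 | (2S)-2-[(2S)-5-formyl-2,3-dihydro-1-benzofuran-2-yl]propyl (E)-3-[4-(tert-butyldimethylsilyloxy)phenyl]prop-2-enoate | C[C@@H](COC(=O)/C=C/c1ccc(O[Si](C)(C)C(C)(C)C)cc1)[C@@H]1Cc2cc(C=O)ccc2O1
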